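**Plan**

1. Retrosynthesis: the cyclohexene ring of the hexahydroindene (C3a–C4–C5–C6=C7–C7a, with the C6=C7 alkene and the carboxyl-bearing C4 next to a ring-fusion carbon) is a Diels–Alder retron. Cutting C3a–C7a and C4–C5 opens both rings to an acyclic (2E,7E,9E,11E,13E)-pentaenoic acid (chain numbering: C1 = carboxyl carbon, C14 = phenyl-bearing carbon; used for all open-chain compounds), whose C4–C5–C6 segment is the three-atom tether that becomes the cyclopentanone; the ketone is carried as a C5 silyl ether.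
2. The open chain is cut at C8–C9 (Negishi coupling), C2=C3 (Wittig) and C5–C6 (allenylzinc addition to an aldehyde); the east triene is cut at two C=C bonds (Wittig, Horner–Wadsworth–Emmons).
3. Forward: east trienyl bromide from 2-ethylacrolein; west vinyl iodide from an auxiliary-derived α-ethyl aldehyde and an enantioenriched propargylic mesylate; fragment union; one thermal intramolecular cycloaddition then closes the five- and six-membered rings together; desilylation and oxidation finish.
4. Stereochemistry: C6 comes from a propargylic alcohol set by asymmetric transfer hydrogenation and C4 from an oxazolidinone auxiliary. These two centres relay, through allylic 1,3-strain, the E alkene geometries and the endo mode, to the four new centres C2, C3, C7 and C10 in the cycloaddition; C5 is a temporary stereocentre erased on oxidation.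

Key step: step 18

Remark: ethyl 2-(triphenyl-λ5-phosphanylidene)butanoate and (4R)-4-benzyl-3-butanoyl-1,3-oxazolidin-2-one are taken as catalogue compounds (each is otherwise one routine step from ethyl 2-bromobutanoate/PPh3 or from (4R)-4-benzyl-1,3-oxazolidin-2-one/butanoyl chloride).

**East fragment**

Step 1
Reactants: 1 2-methylidenebutanal (2-ethylacrolein)
Product: 3 (2E)-2-(bromomethylidene)butanal, via 2,3-dibromo-2-ethylpropanal 2 (not isolated)
Conditions: Br2, CH2Cl2, −78 → 0 °C; then Et3N, 0 °C → rt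
Reagents that add atoms: bromine, BrBr
Why: Addition of bromine to the 1,1-disubstituted alkene followed by E2 loss of HBr (bromination–dehydrobromination, as practised on methacrolein) should give the thermodynamically preferred E bromoenal, with bromine trans to the formyl group.

Step 2
Reactants: 3 (2E)-2-(bromomethylidene)butanal; 4 ethyl 2-(triphenyl-λ5-phosphanylidene)butanoate
Product: 5 ethyl (2E,4E)-5-bromo-2,4-diethylpenta-2,4-dienoate
Conditions: CH2Cl2, rt → 40 °C
Reagents that add atoms: none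
Why: Wittig olefination with a stabilised α-branched ylide is expected to attack the aldehyde rather than the bromoalkene and to give the E trisubstituted alkene.

Step 3
Reactants: 5 ethyl (2E,4E)-5-bromo-2,4-diethylpenta-2,4-dienoate
Product: 6 (2E,4E)-5-bromo-2,4-diethylpenta-2,4-dien-1-ol
Conditions: i-Bu2AlH (2.2 equiv), CH2Cl2, −78 °C; aq. potassium sodium tartrate
Reagents that add atoms: none
Why: 1,2-Reduction of the conjugated ester by the aluminium hydride gives the allylic alcohol and leaves the vinyl bromide untouched.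

Step 4
Reactants: 6 (2E,4E)-5-bromo-2,4-diethylpenta-2,4-dien-1-ol
Product: 7 (2E,4E)-5-bromo-2,4-diethylpenta-2,4-dienal
Conditions: MnO2 (excess), CH2Cl2, rt
Reagents that add atoms: none
Why: MnO2 oxidises allylic alcohols selectively and should not isomerise the alkenes.

Step 5
Reactants: 7 (2E,4E)-5-bromo-2,4-diethylpenta-2,4-dienal; 8 diethyl benzylphosphonate
Product: 10 [(1E,3E,5E)-6-bromo-3,5-diethylhexa-1,3,5-trien-1-yl]benzene, via sodium (diethoxyphosphoryl)(phenyl)methanide 9 (not isolated)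
Conditions: 8, NaH, 15-crown-5 (cat.), THF, 0 °C; then 7, 0 °C → rt
Reagents that add atoms: sodium hydride, [Na+].[H-] (sodium in 9 only)
Why: Horner–Wadsworth–Emmons olefination of an enal with a benzylic phosphonate carbanion should give the E styrene; the bromoalkene has no vicinal vinylic hydrogen, so base cannot eliminate HBr.

**Propargylic mesylate**

Step 6
Reactants: 11 pent-3-yn-2-one
Product: 12 (2R)-pent-3-yn-2-ol
Conditions: RuCl[(R,R)-TsDPEN](p-cymene) (0.5 mol %), KOH (1 mol %), i-PrOH, rt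
Reagents that add atoms: none
Why: Noyori asymmetric transfer hydrogenation of an alkynyl ketone delivers hydride and proton through the six-membered Ru–H/N–H transition state with the alkynyl group in the place of an aryl group, so the (R,R) catalyst should give the R alcohol.

Step 7
Reactants: 12 (2R)-pent-3-yn-2-ol
Product: 13 (2R)-pent-3-yn-2-yl methanesulfonate
Conditions: MsCl, Et3N, CH2Cl2, −78 → −20 °C
Reagents that add atoms: methanesulfonyl chloride, CS(=O)(=O)Cl
Why: Mesylation occurs at oxygen, does not touch the stereocentre and provides the leaving group for SN2′ palladation.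

**α-Ethyl aldehyde**

Step 8
Reactants: 14 (4R)-4-benzyl-3-butanoyl-1,3-oxazolidin-2-one
Product: 16 (4R)-4-benzyl-3-[(2S)-2-(hydroxymethyl)butanoyl]-1,3-oxazolidin-2-one, via trichlorotitanium (Z)-enolate 15 (not isolated)
Conditions: TiCl4, i-Pr2NEt, CH2Cl2, 0 °C; then 1,3,5-trioxane, TiCl4, 0 °C
Reagents that add atoms: 1,3,5-trioxane, C1OCOCO1; titanium tetrachloride, Cl[Ti](Cl)(Cl)Cl (titanium and chlorine in 15 only)
Why: Evans auxiliary-controlled hydroxymethylation: the chelated Z titanium enolate is attacked by TiCl4-activated formaldehyde on the face opposite the benzyl group, which should set the 2S centre (C4 of the later chain).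

Step 9
Reactants: 16 (4R)-4-benzyl-3-[(2S)-2-(hydroxymethyl)butanoyl]-1,3-oxazolidin-2-one
Product: 17 (4R)-4-benzyl-3-[(2S)-2-{[(triethylsilyl)oxy]methyl}butanoyl]-1,3-oxazolidin-2-one
Conditions: Et3SiCl, imidazole, CH2Cl2, 0 °C
Reagents that add atoms: chlorotriethylsilane, CC[Si](Cl)(CC)CC
Why: Standard silylation of the primary alcohol installs an ether that can later be oxidised directly to the aldehyde.

Step 10
Reactants: 17 (4R)-4-benzyl-3-[(2S)-2-{[(triethylsilyl)oxy]methyl}butanoyl]-1,3-oxazolidin-2-one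
Product: 18 (2R)-2-{[(triethylsilyl)oxy]methyl}butan-1-ol
Conditions: LiBH4, MeOH (1 equiv), Et2O, 0 °C
Reagents that add atoms: none
Why: Reductive cleavage of the imide by LiBH4 attacks the exocyclic carbonyl, releases the auxiliary and leaves the stereocentre and the silyl ether intact (the descriptor changes only through priorities).

Step 11
Reactants: 18 (2R)-2-{[(triethylsilyl)oxy]methyl}butan-1-ol
Product: 19 (2S)-2-{[(triethylsilyl)oxy]methyl}butanal
Conditions: Dess–Martin periodinane, NaHCO3, CH2Cl2, 0 °C → rt; used at once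
Reagents that add atoms: none
Why: Buffered Dess–Martin oxidation gives the α-branched aldehyde under non-basic conditions that should not epimerise it.

**West fragment, union and endgame**

Step 12
Reactants: 19 (2S)-2-{[(triethylsilyl)oxy]methyl}butanal; 13 (2R)-pent-3-yn-2-yl methanesulfonate
Product: 21 (3S,4S,5S)-5-methyl-3-{[(triethylsilyl)oxy]methyl}oct-6-yn-4-ol, via ethyl[(P)-penta-2,3-dien-2-yl]zinc 20 (not isolated)
Conditions: Pd(OAc)2 (5 mol %), PPh3 (5 mol %), Et2Zn (3 equiv), THF, −78 → −20 °C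
Reagents that add atoms: diethylzinc, CC[Zn]CC (zinc and ethyl in 20 only)
Why: Marshall propargylation: zerovalent palladium displaces the mesylate anti (SN2′), transmetalation with Et2Zn gives the allenylzinc with retention, and its SE2′ addition through a cyclic transition state should give the 5,6-anti adduct with net inversion at the propargylic carbon (6S) on the Felkin face of 19 (4,5-syn, reagent and substrate control matched).

Step 13
Reactants: 21 (3S,4S,5S)-5-methyl-3-{[(triethylsilyl)oxy]methyl}oct-6-yn-4-ol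
Product: 22 tert-butyl(dimethyl){[(3S,4S,5S)-5-methyl-3-{[(triethylsilyl)oxy]methyl}oct-6-yn-4-yl]oxy}silane
Conditions: TBSOTf, 2,6-lutidine, CH2Cl2, −78 → 0 °C
Reagents that add atoms: tert-butyldimethylsilyl trifluoromethanesulfonate, CC(C)(C)[Si](C)(C)OS(=O)(=O)C(F)(F)F
Why: Silylation of the hindered secondary alcohol with the silyl triflate protects the C5 oxygen for the oxidation and organometallic steps.

Step 14
Reactants: 22 tert-butyl(dimethyl){[(3S,4S,5S)-5-methyl-3-{[(triethylsilyl)oxy]methyl}oct-6-yn-4-yl]oxy}silane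
Product: 24 (2E,4S,5S,6S)-5-[(tert-butyldimethylsilyl)oxy]-2-iodo-4-methyl-6-{[(triethylsilyl)oxy]methyl}oct-2-ene, via alkenylzirconocene chloride 23 (not isolated)
Conditions: Cp2Zr(H)Cl (3 equiv), THF, 50 °C; then I2, THF, 0 °C
Reagents that add atoms: iodine, II; Cp2Zr(H)Cl, [H][Zr](Cl)(C1C=CC=C1)C1C=CC=C1 (zirconium in 23 only)
Why: Hydrozirconation adds Zr–H syn across the alkyne and, with excess reagent and warming, places zirconium on the less hindered methyl-bearing carbon away from the branched C6; iodinolysis with retention should give the E trisubstituted vinyl iodide.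

Step 15
Reactants: 24 (2E,4S,5S,6S)-5-[(tert-butyldimethylsilyl)oxy]-2-iodo-4-methyl-6-{[(triethylsilyl)oxy]methyl}oct-2-ene; 4 ethyl 2-(triphenyl-λ5-phosphanylidene)butanoate
Product: 26 ethyl (2E,4S,5S,6S,7E)-5-[(tert-butyldimethylsilyl)oxy]-2,4-diethyl-8-iodo-6-methylnona-2,7-dienoate, via (2R,3S,4S,5E)-3-[(tert-butyldimethylsilyl)oxy]-2-ethyl-6-iodo-4-methylhept-5-enal 25 (not isolated)
Conditions: (COCl)2, DMSO, CH2Cl2, −78 → −40 °C; i-Pr2NEt, −78 → 0 °C; then 4, CH2Cl2, 40 °C
Reagents that add atoms: none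
Why: Swern conditions cleave and oxidise the primary triethylsilyl ether directly while the secondary TBS ether survives, and trapping the epimerisable aldehyde in situ by Wittig olefination with the stabilised ylide should give the E enoate without loss of the C4 configuration.

Step 16
Reactants: 10 [(1E,3E,5E)-6-bromo-3,5-diethylhexa-1,3,5-trien-1-yl]benzene; 26 ethyl (2E,4S,5S,6S,7E)-5-[(tert-butyldimethylsilyl)oxy]-2,4-diethyl-8-iodo-6-methylnona-2,7-dienoate
Product: 29 ethyl (2E,4S,5S,6S,7E,9E,11E,13E)-5-[(tert-butyldimethylsilyl)oxy]-2,4,10,12-tetraethyl-6,8-dimethyl-14-phenyltetradeca-2,7,9,11,13-pentaenoate, via trienyllithium 27 (not isolated), via trienylzinc chloride 28 (not isolated)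
Conditions: 10, t-BuLi (2.0 equiv), Et2O, −78 °C; ZnCl2 (THF), −78 → 0 °C; then 26, Pd(PPh3)4 (5 mol %), THF, rt, dark
Reagents that add atoms: tert-butyllithium, [Li]C(C)(C)C (lithium in 27 only); zinc chloride, Cl[Zn]Cl (zinc and chlorine in 28 only)
Why: Negishi coupling: bromine–lithium exchange and transmetalation to zinc keep the alkene geometry, and palladium-catalysed coupling of the alkenylzinc with the vinyl iodide (retention at both sp2 carbons) joins C8–C9 in the presence of the ester.

Step 17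
Reactants: 29 ethyl (2E,4S,5S,6S,7E,9E,11E,13E)-5-[(tert-butyldimethylsilyl)oxy]-2,4,10,12-tetraethyl-6,8-dimethyl-14-phenyltetradeca-2,7,9,11,13-pentaenoate
Product: 30 (2E,4S,5S,6S,7E,9E,11E,13E)-5-[(tert-butyldimethylsilyl)oxy]-2,4,10,12-tetraethyl-6,8-dimethyl-14-phenyltetradeca-2,7,9,11,13-pentaenoic acid
Conditions: LiOH·H2O, THF/MeOH/H2O, 25 °C, dark; then 1 M HCl to pH 4, 0 °C
Reagents that add atoms: lithium hydroxide, [Li+].[OH-]
Why: Saponification is done on the open chain at room temperature, because after cyclisation the carboxyl carbon sits on a quaternary centre next to a second one; the silyl ether and the polyene should tolerate LiOH.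

Step 18
Reactants: 30 (2E,4S,5S,6S,7E,9E,11E,13E)-5-[(tert-butyldimethylsilyl)oxy]-2,4,10,12-tetraethyl-6,8-dimethyl-14-phenyltetradeca-2,7,9,11,13-pentaenoic acid
Product: 31 (1S,2S,3S,3aR,4R,5R,7aR)-2-[(tert-butyldimethylsilyl)oxy]-3,4,5-triethyl-5-[(1E,3E)-2-ethyl-4-phenylbuta-1,3-dien-1-yl]-1,7-dimethyl-2,3,3a,4,5,7a-hexahydro-1H-indene-4-carboxylic acid
Conditions: toluene (0.01 M), BHT (cat.), 110 °C, argon, dark
Reagents that add atoms: none
Why: A concerted, suprafacial [4+2] cycloaddition between the 7E,9E-diene (HOMO raised by three alkyl groups and by conjugation with the 11,13-styryl diene) and the 2E-enoic acid (LUMO) forms C3–C7 and C2–C10 through one boat-like transition state. The closest known reaction type is the thermal intramolecular Diels–Alder reaction of 1,3,8-nonatrienes with a carbonyl-activated dienophile, which gives hexahydroindenes. The six-membered ring closes by the cycloaddition itself (both new bonds), and the five-membered ring closes in the same event by the C3–C7 bond across the three-atom tether C4–C5–C6, in the exo-tether, trans-fused mode. C7 and C3 follow from the diene face attacked, which C6 controls (allylic 1,3-strain with the C8 methyl group holds C6–H in the diene plane, so the tether reaches one face only) and C4 reinforces (the same strain with the C2 ethyl group); C2 follows from the E dienophile (CO2H cis to H-3), C10 from the 9E diene (side chain cis to the C7–C6 bond), and the trans ring fusion from the transition state with carboxyl endo and tether exo. The step needs site selectivity among three overlapping dienes, which the tether length secures (only the 7,9-diene gives a five-membered ring), endo selectivity, which the planar carboxyl group under the diene and the bulkier C2 ethyl group outside should secure, and configurational integrity at C4 and C6, which the C5 silyl ether (no enolisable ketone) secures.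

Step 19
Reactants: 31 (1S,2S,3S,3aR,4R,5R,7aR)-2-[(tert-butyldimethylsilyl)oxy]-3,4,5-triethyl-5-[(1E,3E)-2-ethyl-4-phenylbuta-1,3-dien-1-yl]-1,7-dimethyl-2,3,3a,4,5,7a-hexahydro-1H-indene-4-carboxylic acid
Product: 32 (1S,2S,3S,3aR,4R,5R,7aR)-3,4,5-triethyl-5-[(1E,3E)-2-ethyl-4-phenylbuta-1,3-dien-1-yl]-2-hydroxy-1,7-dimethyl-2,3,3a,4,5,7a-hexahydro-1H-indene-4-carboxylic acid
Conditions: HF·pyridine, pyridine, THF, 0 °C → rt
Reagents that add atoms: none
Why: Fluoride-driven cleavage of the Si–O bond frees the ring alcohol, which lies on the face opposite the carboxyl group, so lactonisation is not expected.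

Step 20
Reactants: 32 (1S,2S,3S,3aR,4R,5R,7aR)-3,4,5-triethyl-5-[(1E,3E)-2-ethyl-4-phenylbuta-1,3-dien-1-yl]-2-hydroxy-1,7-dimethyl-2,3,3a,4,5,7a-hexahydro-1H-indene-4-carboxylic acid
Product: 33 (1S,3S,3aR,4R,5R,7aR)-3,4,5-triethyl-5-[(1E,3E)-2-ethyl-4-phenylbuta-1,3-dien-1-yl]-1,7-dimethyl-2-oxo-2,3,3a,4,5,7a-hexahydro-1H-indene-4-carboxylic acid (CNP0134269.1)
Conditions: Dess–Martin periodinane, NaHCO3, CH2Cl2, 0 °C → rt
Reagents that add atoms: none
Why: Dess–Martin oxidation of the secondary alcohol gives the cyclopentanone under buffered conditions; both α-stereocentres already have the more stable trans arrangement to their ring neighbours, so enolisation should not erode them.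

**Compound list**

1 | 2-methylidenebutanal (2-ethylacrolein) | CCC(=C)C=O | starting material
2 | 2,3-dibromo-2-ethylpropanal (racemic) | CCC(Br)(CBr)C=O | intermediate
3 | (2E)-2-(bromomethylidene)butanal | O=C/C(CC)=C/Br | intermediate
4 | ethyl 2-(triphenyl-λ5-phosphanylidene)butanoate | CCOC(=O)C(CC)=P(c1ccccc1)(c1ccccc1)c1ccccc1 | starting material
5 | ethyl (2E,4E)-5-bromo-2,4-diethylpenta-2,4-dienoate | CCOC(=O)/C(CC)=C/C(CC)=C/Br | intermediate
6 | (2E,4E)-5-bromo-2,4-diethylpenta-2,4-dien-1-ol | OC/C(CC)=C/C(CC)=C/Br | intermediate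
7 | (2E,4E)-5-bromo-2,4-diethylpenta-2,4-dienal | O=C/C(CC)=C/C(CC)=C/Br | intermediate
8 | diethyl benzylphosphonate | CCOP(=O)(Cc1ccccc1)OCC | starting material
9 | sodium (diethoxyphosphoryl)(phenyl)methanide | [Na+].CCOP(=O)([CH-]c1ccccc1)OCC | intermediate
10 | [(1E,3E,5E)-6-bromo-3,5-diethylhexa-1,3,5-trien-1-yl]benzene | Br/C=C(CC)/C=C(CC)/C=C/c1ccccc1 | intermediate
11 | pent-3-yn-2-one | CC#CC(C)=O | starting material
12 | (2R)-pent-3-yn-2-ol | CC#C[C@@H](C)O | intermediate
13 | (2R)-pent-3-yn-2-yl methanesulfonate | CC#C[C@@H](C)OS(C)(=O)=O | intermediate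
14 | (4R)-4-benzyl-3-butanoyl-1,3-oxazolidin-2-one | CCCC(=O)N1[C@H](Cc2ccccc2)COC1=O | starting material
15 | trichlorotitanium (Z)-enolate of 14 | CC/C=C(\O[Ti](Cl)(Cl)Cl)N1[C@H](Cc2ccccc2)COC1=O | intermediate
16 | (4R)-4-benzyl-3-[(2S)-2-(hydroxymethyl)butanoyl]-1,3-oxazolidin-2-one | CC[C@@H](CO)C(=O)N1[C@H](Cc2ccccc2)COC1=O | intermediate
17 | (4R)-4-benzyl-3-[(2S)-2-{[(triethylsilyl)oxy]methyl}butanoyl]-1,3-oxazolidin-2-one | CC[C@@H](CO[Si](CC)(CC)CC)C(=O)N1[C@H](Cc2ccccc2)COC1=O | intermediate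
18 | (2R)-2-{[(triethylsilyl)oxy]methyl}butan-1-ol | OC[C@@H](CC)CO[Si](CC)(CC)CC | intermediate
19 | (2S)-2-{[(triethylsilyl)oxy]methyl}butanal | O=C[C@@H](CC)CO[Si](CC)(CC)CC | intermediate
20 | ethyl[(P)-penta-2,3-dien-2-yl]zinc | CC[Zn]C(C)=[C@]=C(C)[H] | intermediate
21 | (3S,4S,5S)-5-methyl-3-{[(triethylsilyl)oxy]methyl}oct-6-yn-4-ol | CC[Si](CC)(CC)OC[C@H](CC)[C@@H](O)[C@@H](C)C#CC | intermediate
22 | tert-butyl(dimethyl){[(3S,4S,5S)-5-methyl-3-{[(triethylsilyl)oxy]methyl}oct-6-yn-4-yl]oxy}silane | CC[Si](CC)(CC)OC[C@H](CC)[C@@H](O[Si](C)(C)C(C)(C)C)[C@@H](C)C#CC | intermediate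
23 | chlorobis(cyclopentadienyl)[(2E,4S,5S,6S)-5-[(tert-butyldimethylsilyl)oxy]-4-methyl-6-{[(triethylsilyl)oxy]methyl}oct-2-en-2-yl]zirconium | CC[Si](CC)(CC)OC[C@H](CC)[C@@H](O[Si](C)(C)C(C)(C)C)[C@@H](C)/C=C(C)/[Zr](Cl)(C1C=CC=C1)C1C=CC=C1 | intermediate
24 | (2E,4S,5S,6S)-5-[(tert-butyldimethylsilyl)oxy]-2-iodo-4-methyl-6-{[(triethylsilyl)oxy]methyl}oct-2-ene | CC[Si](CC)(CC)OC[C@H](CC)[C@@H](O[Si](C)(C)C(C)(C)C)[C@@H](C)/C=C(C)/I | intermediate
25 | (2R,3S,4S,5E)-3-[(tert-butyldimethylsilyl)oxy]-2-ethyl-6-iodo-4-methylhept-5-enal | O=C[C@H](CC)[C@@H](O[Si](C)(C)C(C)(C)C)[C@@H](C)/C=C(C)/I | intermediate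
26 | ethyl (2E,4S,5S,6S,7E)-5-[(tert-butyldimethylsilyl)oxy]-2,4-diethyl-8-iodo-6-methylnona-2,7-dienoate | CCOC(=O)/C(CC)=C/[C@H](CC)[C@@H](O[Si](C)(C)C(C)(C)C)[C@@H](C)/C=C(C)/I | intermediate
27 | [(1E,3E,5E)-2,4-diethyl-6-phenylhexa-1,3,5-trien-1-yl]lithium | [Li]/C=C(CC)/C=C(CC)/C=C/c1ccccc1 | intermediate
28 | chloro[(1E,3E,5E)-2,4-diethyl-6-phenylhexa-1,3,5-trien-1-yl]zinc | Cl[Zn]/C=C(CC)/C=C(CC)/C=C/c1ccccc1 | intermediate
29 | ethyl (2E,4S,5S,6S,7E,9E,11E,13E)-5-[(tert-butyldimethylsilyl)oxy]-2,4,10,12-tetraethyl-6,8-dimethyl-14-phenyltetradeca-2,7,9,11,13-pentaenoate | CCOC(=O)/C(CC)=C/[C@H](CC)[C@@H](O[Si](C)(C)C(C)(C)C)[C@@H](C)/C=C(C)/C=C(CC)/C=C(CC)/C=C/c1ccccc1 | intermediate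
30 | (2E,4S,5S,6S,7E,9E,11E,13E)-5-[(tert-butyldimethylsilyl)oxy]-2,4,10,12-tetraethyl-6,8-dimethyl-14-phenyltetradeca-2,7,9,11,13-pentaenoic acid | OC(=O)/C(CC)=C/[C@H](CC)[C@@H](O[Si](C)(C)C(C)(C)C)[C@@H](C)/C=C(C)/C=C(CC)/C=C(CC)/C=C/c1ccccc1 | intermediate
31 | (1S,2S,3S,3aR,4R,5R,7aR)-2-[(tert-butyldimethylsilyl)oxy]-3,4,5-triethyl-5-[(1E,3E)-2-ethyl-4-phenylbuta-1,3-dien-1-yl]-1,7-dimethyl-2,3,3a,4,5,7a-hexahydro-1H-indene-4-carboxylic acid | CCC(/C=C/c1ccccc1)=C\[C@@]1(CC)C=C(C)[C@@H]2[C@H]([C@H](CC)[C@@H](O[Si](C)(C)C(C)(C)C)[C@H]2C)[C@@]1(CC)C(=O)O | intermediate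
32 | (1S,2S,3S,3aR,4R,5R,7aR)-3,4,5-triethyl-5-[(1E,3E)-2-ethyl-4-phenylbuta-1,3-dien-1-yl]-2-hydroxy-1,7-dimethyl-2,3,3a,4,5,7a-hexahydro-1H-indene-4-carboxylic acid | CCC(/C=C/c1ccccc1)=C\[C@@]1(CC)C=C(C)[C@@H]2[C@H]([C@H](CC)[C@@H](O)[C@H]2C)[C@@]1(CC)C(=O)O | intermediate
33 | (1S,3S,3aR,4R,5R,7aR)-3,4,5-triethyl-5-[(1E,3E)-2-ethyl-4-phenylbuta-1,3-dien-1-yl]-1,7-dimethyl-2-oxo-2,3,3a,4,5,7a-hexahydro-1H-indene-4-carboxylic acid | CCC(/C=C/c1ccccc1)=C\[C@@]1(CC)C=C(C)[C@@H]2[C@H]([C@H](CC)C(=O)[C@H]2C)[C@@]1(CC)C(=O)O | target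

**Totals and risks**

Total step count: 20. Longest linear sequence: 13 steps (steps 8–20, from 14).

Steps most likely to fail:

1. Step 18 (cycloaddition). What may go wrong: competition between the carboxyl-endo and carboxyl-exo transition states (cis-fused isomer), or a cycloaddition so slow at the doubly quaternary C2–C10 bond that the polyene isomerises or polymerises first. The fallback sets out from 29 and comes back at 31, and changes the dienophile to a Lewis-acid-activated enal. Ester 29 would be reduced with i-Bu2AlH to the (2E,4S,5S,6S,7E,9E,11E,13E)-pentaen-1-ol F1 and oxidised with MnO2 to the corresponding pentaenal F2. The enal would then be cyclised at −78 to −20 °C with Me2AlCl in CH2Cl2, where complexation should enforce the carbonyl-endo mode, to the hexahydroindene-4-carbaldehyde F3. Pinnick oxidation (NaClO2, NaH2PO4, 2-methylbut-2-ene, t-BuOH/H2O) of this neopentyl aldehyde would give 31.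

2. Step 12 (allenylzinc addition). What may go wrong: erosion of the anti selectivity or of the enantiomeric purity through equilibration of the allenylzinc intermediate, or ethyl transfer to the aldehyde. The fallback sets out from 19 and comes back at 22, and replaces the propargylation by a crotylation with later alkyne construction. Roush crotylboration of 19 with the (E)-crotylboronate of diisopropyl (R,R)-tartrate (the enantiomer expected to be matched with the Felkin preference of 19; toluene, −78 °C) would give the anti homoallylic alcohol (3S,4S,5S)-3-methyl-5-{[(triethylsilyl)oxy]methyl}hept-1-en-4-ol F4. Silylation (TBSOTf, 2,6-lutidine) would give the bis-silyl ether F5, ozonolysis (O3, CH2Cl2, −78 °C; PPh3) the aldehyde F6, and CBr4/PPh3 the 1,1-dibromoalkene F7. Treatment with n-BuLi (2 equiv, −78 °C) and then MeI would give 22.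

3. Step 16 (fragment union). What may go wrong: loss of alkene geometry or oligomerisation during bromine–lithium exchange on the conjugated triene, and homocoupling of the organozinc. The fallback sets out from 10 and comes back at 29, and uses a boron nucleophile with no organolithium. Miyaura borylation of 10 (B2pin2, PdCl2(PPh3)2, PPh3, KOPh, toluene, 50 °C) would give the trienyl pinacol boronate F8. Suzuki–Miyaura coupling of this boronate with 26 (Pd(PPh3)4, aq. K3PO4, THF, rt → 40 °C) would give 29.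

**Further compounds**

F1 | step 18 | (2E,4S,5S,6S,7E,9E,11E,13E)-5-[(tert-butyldimethylsilyl)oxy]-2,4,10,12-tetraethyl-6,8-dimethyl-14-phenyltetradeca-2,7,9,11,13-pentaen-1-ol | OC/C(CC)=C/[C@H](CC)[C@@H](O[Si](C)(C)C(C)(C)C)[C@@H](C)/C=C(C)/C=C(CC)/C=C(CC)/C=C/c1ccccc1
F2 | step 18 | (2E,4S,5S,6S,7E,9E,11E,13E)-5-[(tert-butyldimethylsilyl)oxy]-2,4,10,12-tetraethyl-6,8-dimethyl-14-phenyltetradeca-2,7,9,11,13-pentaenal | O=C/C(CC)=C/[C@H](CC)[C@@H](O[Si](C)(C)C(C)(C)C)[C@@H](C)/C=C(C)/C=C(CC)/C=C(CC)/C=C/c1ccccc1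
F3 | step 18 | (1S,2S,3S,3aR,4R,5R,7aR)-2-[(tert-butyldimethylsilyl)oxy]-3,4,5-triethyl-5-[(1E,3E)-2-ethyl-4-phenylbuta-1,3-dien-1-yl]-1,7-dimethyl-2,3,3a,4,5,7a-hexahydro-1H-indene-4-carbaldehyde | CCC(/C=C/c1ccccc1)=C\[C@@]1(CC)C=C(C)[C@@H]2[C@H]([C@H](CC)[C@@H](O[Si](C)(C)C(C)(C)C)[C@H]2C)[C@@]1(CC)C=O
F4 | step 12 | (3S,4S,5S)-3-methyl-5-{[(triethylsilyl)oxy]methyl}hept-1-en-4-ol | CC[Si](CC)(CC)OC[C@H](CC)[C@@H](O)[C@@H](C)C=C
F5 | step 12 | tert-butyl(dimethyl){[(3S,4S,5S)-3-methyl-5-{[(triethylsilyl)oxy]methyl}hept-1-en-4-yl]oxy}silane | CC[Si](CC)(CC)OC[C@H](CC)[C@@H](O[Si](C)(C)C(C)(C)C)[C@@H](C)C=C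
F6 | step 12 | (2R,3R,4S)-3-[(tert-butyldimethylsilyl)oxy]-2-methyl-4-{[(triethylsilyl)oxy]methyl}hexanal | CC[Si](CC)(CC)OC[C@H](CC)[C@@H](O[Si](C)(C)C(C)(C)C)[C@@H](C)C=O
F7 | step 12 | (3S,4S,5S)-1,1-dibromo-4-[(tert-butyldimethylsilyl)oxy]-3-methyl-5-{[(triethylsilyl)oxy]methyl}hept-1-ene | CC[Si](CC)(CC)OC[C@H](CC)[C@@H](O[Si](C)(C)C(C)(C)C)[C@@H](C)C=C(Br)Br
F8 | step 16 | 2-[(1E,3E,5E)-2,4-diethyl-6-phenylhexa-1,3,5-trien-1-yl]-4,4,5,5-tetramethyl-1,3,2-dioxaborolane | CC1(C)OB(/C=C(CC)/C=C(CC)/C=C/c2ccccc2)OC1(C)C
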